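## Retrosynthetic overview

1. Target ⇒ chromane-5,7-diol 27 (double Vilsmeier–Haack formylation last) ⇒ methyl ketal 26 (OMe replaced by H with retention) ⇒ o-quinone methide 25 + methyl enol ether 21 (hetero-Diels–Alder; the dihydropyran ring is formed last).
2. 21 ⇒ spiro ketone 19 ⇒ carbinol 18 ⇒ cyclic allylsilane 16 (SE2' protodesilylation places C=C between the spiro-bound CH and the isopropyl-bearing carbon).
3. 16 ⇒ triene 15 by a silicon-tethered intramolecular Diels–Alder reaction that builds the cyclohexene on a bought cyclopentane; 15 ⇒ (S)-allylic alcohol 6 (CBS reduction) + bromodiene 12 + Me2SiCl2.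
4. Enabling feature: in the cyclohexene, the vinylic CH and the CH–CH3 carbon both flank the spiro carbon, and the spiro carbon is bonded to the O-bearing CH of the cyclopentane. An O–SiMe2 link from that oxygen to the diene terminus closes a five-membered ring that must be cis-fused to the cyclopentane, so the exocyclic (E)-ethylidene is attacked on its O-face and the remaining C–Si bond is allylic, where the ring C=C has to end.
5. Ring order: cyclopentane and arene bought → cyclohexene (step 7) → dihydropyran (step 13).

Key step: step 7

Assumption: the dehydrobromination in step 4 is taken to give the E bromoenal; the Z isomer would be carried through in the same way, because the silicon-bearing carbon of 16 becomes sp2 in step 8 and only the rate of step 7 depends on the diene geometry.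

## Route

Step 1
Reactants: 1 cyclopentanone; 2 acetaldehyde
Product: 5 (2E)-2-ethylidenecyclopentan-1-one, via aldol adduct 3 (not isolated), via mesylate 4 (not isolated)
Conditions: LiN(iPr)2, THF, −78 °C; 2; then MeSO2Cl, −78 → 0 °C; then 1,8-diazabicyclo[5.4.0]undec-7-ene, 0 °C
Reagents that add atoms: none
Why: Directed aldol addition of the lithium enolate, sulfonylation of the aldolate and E1cB elimination should give the exocyclic enone, the E isomer (methyl anti to C=O) being the favoured outcome of this aldol condensation sequence.

Step 2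
Reactants: 5 (2E)-2-ethylidenecyclopentan-1-one
Product: 6 (1S,2E)-2-ethylidenecyclopentan-1-ol
Conditions: (3aR)-1-methyl-3,3-diphenylhexahydropyrrolo[1,2-c][1,3,2]oxazaborole (0.1 equiv), BH3·SMe2, THF, −20 °C; MeOH quench
Reagents that add atoms: none
Why: Corey–Bakshi–Shibata 1,2-reduction in which the sp2 alkylidene carbon acts as the large group, so the (R)-catalyst should deliver hydride to the face that gives the (S)-carbinol, the only stereocentre set by catalysis.

Step 3
Reactants: 7 3-methylbutanal; 8 formaldehyde
Product: 9 3-methyl-2-methylidenebutanal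
Conditions: 37% aq. 8, pyrrolidine (0.1 equiv), propanoic acid (0.1 equiv), iPrOH, 45 °C
Reagents that add atoms: none
Why: Amine-catalysed Mannich-type α-methylenation (enamine addition to formaldehyde, then β-elimination) is a standard entry to 2-alkylacroleins.

Step 4
Reactants: 9 3-methyl-2-methylidenebutanal
Product: 11 (2E)-3-bromo-2-(propan-2-yl)prop-2-enal, via dibromide 10 (not isolated)
Conditions: Br2, CH2Cl2, 0 °C; then Et3N, 0 °C → rt
Reagents that add atoms: bromine BrBr
Why: Bromine addition to the C=C bond and base-induced dehydrobromination (CH2Br proton, α-bromide) should give the β-bromoenal, with Br anti to CHO expected as the favoured isomer.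

Step 5
Reactants: 11 (2E)-3-bromo-2-(propan-2-yl)prop-2-enal
Product: 12 (1E)-1-bromo-2-(propan-2-yl)buta-1,3-diene
Conditions: Ph3PCH3Br, KN(SiMe3)2, THF, 0 °C; then 11, −78 → 0 °C
Reagents that add atoms: methyltriphenylphosphonium bromide C[P+](c1ccccc1)(c1ccccc1)c1ccccc1.[Br-]
Why: Wittig methylenation of the aldehyde leaves the bromoalkene untouched, so its geometry is carried into the diene.

Step 6
Reactants: 12 (1E)-1-bromo-2-(propan-2-yl)buta-1,3-diene; 6 (1S,2E)-2-ethylidenecyclopentan-1-ol
Product: 15 {[(1S,2E)-2-ethylidenecyclopentyl]oxy}(dimethyl)[(1E)-2-(propan-2-yl)buta-1,3-dien-1-yl]silane, via dienyllithium 13 (not isolated), via chlorosilane 14 (not isolated)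
Conditions: t-BuLi (2 equiv), Et2O, −78 °C; cannulate into Me2SiCl2 (5 equiv), −78 °C → rt; evaporate volatiles; then 6, imidazole, CH2Cl2, 0 °C → rt
Reagents that add atoms: dichlorodimethylsilane C[Si](C)(Cl)Cl
Why: Br–Li exchange proceeds with retention of alkene geometry, excess Me2SiCl2 is substituted once, and the chlorosilane silylates the secondary alcohol (standard silyl ether formation) to install the temporary O–Si–C tether.

Step 7
Reactants: 15 {[(1S,2E)-2-ethylidenecyclopentyl]oxy}(dimethyl)[(1E)-2-(propan-2-yl)buta-1,3-dien-1-yl]silane
Product: 16 tricyclic allylsilane (10-methyl-7-(propan-2-yl)spiro[4.5]dec-7-ene whose C-1 oxygen and C-6 are bridged by SiMe2)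
Conditions: PhMe (0.01 M), 2,6-di-tert-butyl-4-methylphenol (trace), 180 °C, sealed tube
Reagents that add atoms: none
Why: Thermal, concerted but asynchronous [4+2] cycloaddition of the 1-silyl diene across the exocyclic ethylidene C=C, i.e. a type 1 intramolecular Diels–Alder reaction with a temporary silicon tether (closest known type: silyl-ether-tethered Diels–Alder reactions of unactivated trienes). The cyclohexene is closed by the cycloaddition itself (two C–C bonds, one to the future spiro carbon), and the 1-oxa-2-silacyclopentane is closed by the proximal C–C bond in the fused mode (three-atom O–Si link between diene terminus and ring alkene carbon). The spiro carbon is set by the carbinol centre, because the five-membered tether ring can only be cis-fused to the cyclopentane and the diene terminus therefore adds to the alkene face syn to oxygen. The CH–CH3 centre follows from the E geometry of the ethylidene group by suprafacial addition (methyl syn to the ring CH2), and the Si–CH centre (endo or exo) does not matter because it becomes sp2 in step 8. The step needs regioselectivity (silylated terminus to the ring carbon, against the directing effect of the isopropyl group) and facial selectivity, and both are enforced by the tether rather than by electronic bias.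

Step 8
Reactants: 16 tricyclic allylsilane
Product: 18 (1S,5R,10S)-10-methyl-7-(propan-2-yl)spiro[4.5]dec-6-en-1-ol, via silyl trifluoroacetate 17 (not isolated)
Conditions: CF3CO2H (1.5 equiv), CH2Cl2, 0 °C; then K2CO3, MeOH, rt
Reagents that add atoms: none
Why: Protodesilylation of the allylsilane in the SE2' sense (protonation at the γ-carbon, β-silyl cation, loss of silicon) should move the double bond next to the spiro carbon regiospecifically, and methanolysis then cleaves the remaining Si–O bond.

Step 9
Reactants: 18 (1S,5R,10S)-10-methyl-7-(propan-2-yl)spiro[4.5]dec-6-en-1-ol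
Product: 19 (5R,10S)-10-methyl-7-(propan-2-yl)spiro[4.5]dec-6-en-1-one
Conditions: Dess–Martin periodinane, CH2Cl2, rt
Reagents that add atoms: none
Why: Dess–Martin oxidation of the secondary alcohol, whose stereocentre has served as tether anchor and control element; the quaternary α-carbon cannot epimerise.

Step 10
Reactants: 19 (5R,10S)-10-methyl-7-(propan-2-yl)spiro[4.5]dec-6-en-1-one
Product: 20 (2RS,5R,10S)-2,10-dimethyl-7-(propan-2-yl)spiro[4.5]dec-6-en-1-one
Conditions: LiN(iPr)2 (1.05 equiv), THF, −78 °C; MeI, −78 → −20 °C
Reagents that add atoms: iodomethane CI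
Why: Kinetic enolate alkylation at the only enolisable α-position (the other is the spiro carbon); the new centre forms as epimers and is erased in step 11.

Step 11
Reactants: 20 (2RS,5R,10S)-2,10-dimethyl-7-(propan-2-yl)spiro[4.5]dec-6-en-1-one
Product: 21 (5R,10S)-1-methoxy-2,10-dimethyl-7-(propan-2-yl)spiro[4.5]deca-1,6-diene
Conditions: KN(SiMe3)2, THF–DMPU, −78 °C; MeOSO2CF3; purify on basic alumina
Reagents that add atoms: methyl trifluoromethanesulfonate COS(=O)(=O)C(F)(F)F
Why: O-Alkylation of the hindered, fully substituted potassium enolate by a hard electrophile in a dipolar medium should give the tetrasubstituted methyl enol ether, since C-methylation would have to create a quaternary carbon next to the spiro centre.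

Step 12
Reactants: 22 2,4,6-trihydroxybenzaldehyde
Product: 23 2,4,6-tris[(tert-butoxycarbonyl)oxy]benzaldehyde
Conditions: Boc2O (3.3 equiv), iPr2NEt, 4-(dimethylamino)pyridine (0.05 equiv), THF, 0 °C → rt
Reagents that add atoms: di-tert-butyl dicarbonate CC(C)(C)OC(=O)OC(=O)OC(C)(C)C
Why: Nucleophile-catalysed carbonate formation on all three phenols (standard acylation).

Step 13
Reactants: 23 2,4,6-tris[(tert-butoxycarbonyl)oxy]benzaldehyde; 21 (5R,10S)-1-methoxy-2,10-dimethyl-7-(propan-2-yl)spiro[4.5]deca-1,6-diene
Product: 26 cis-fused 2-methoxychroman ketal (the target skeleton with OMe on the O–C carbon, H at both formyl positions and OBoc at both phenols), via phenoxide carbonate 24 (not isolated), via o-quinone methide 25 (not isolated)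
Conditions: 21 (1 equiv), 23 (3 equiv), Et2O, −78 °C; iBuMgBr (3 equiv) dropwise; −78 °C → rt
Reagents that add atoms: isobutylmagnesium bromide CC(C)C[Mg]Br
Why: Grignard addition to the aldehyde triggers carbonate migration and β-elimination to the o-quinone methide, which should undergo an inverse-electron-demand hetero-Diels–Alder reaction with the enol ether (known low-temperature o-quinone methide/enol ether cycloaddition): C–C bond to the nucleophilic methyl-bearing carbon and C–O bond to the methoxy carbon by syn addition (cis-fused ketal), methoxy endo with the E quinone methide placing isobutyl cis to the angular methyl, and approach anti to the CH(CH3) arm of the spiro ring, whose methyl lies over the other face.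

Step 14
Reactants: 26 cis-fused 2-methoxychroman ketal
Product: 27 chromane-5,7-diol (the target without its two formyl groups)
Conditions: iBu2AlH (8 equiv), CH2Cl2, −78 → 23 °C; aq. potassium sodium tartrate
Reagents that add atoms: none
Why: iBu2AlH should bind the more basic exocyclic methoxy oxygen and deliver hydride within the ion pair to the face from which methoxide leaves (reductive ketal cleavage with retention, as known for ketals and bicyclic acetals), placing H cis to the angular methyl and keeping the cis ring fusion, while the excess reagent also cleaves both aryl carbonates.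

Step 15
Reactants: 27 chromane-5,7-diol
Product: 29 CNP0121396.2, via bis(iminium) salt 28 (not isolated)
Conditions: POCl3 (4 equiv), DMF, EtOAc, 0 °C → rt; then aq. NaOAc, 50 °C
Reagents that add atoms: N,N-dimethylformamide CN(C)C=O; water O
Why: Double Vilsmeier–Haack formylation at the two free ring positions, each flanked by two oxygens, as used for diformylphloroglucinols; hydrolysis of the bis(iminium) salt should give the dialdehyde.

## Compound list

1 | cyclopentanone | O=C1CCCC1 | starting material
2 | acetaldehyde | CC=O | starting material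
3 | 2-(1-hydroxyethyl)cyclopentan-1-one (as lithium alkoxide, diastereomer mixture) | CC(O)C1CCCC1=O | intermediate
4 | 1-(2-oxocyclopentyl)ethyl methanesulfonate (diastereomer mixture) | CC(OS(C)(=O)=O)C1CCCC1=O | intermediate
5 | (2E)-2-ethylidenecyclopentan-1-one | C/C=C1\CCCC1=O | intermediate
6 | (1S,2E)-2-ethylidenecyclopentan-1-ol | O[C@H]1CCC/C1=C\C | intermediate
7 | 3-methylbutanal | CC(C)CC=O | starting material
8 | formaldehyde | C=O | starting material
9 | 3-methyl-2-methylidenebutanal | C=C(C=O)C(C)C | intermediate
10 | 2-bromo-2-(bromomethyl)-3-methylbutanal (racemic) | BrCC(Br)(C=O)C(C)C | intermediate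
11 | (2E)-3-bromo-2-(propan-2-yl)prop-2-enal | O=C/C(C(C)C)=C/Br | intermediate
12 | (1E)-1-bromo-2-(propan-2-yl)buta-1,3-diene | Br/C=C(/C=C)C(C)C | intermediate
13 | [(1E)-2-(propan-2-yl)buta-1,3-dien-1-yl]lithium | [Li]/C=C(/C=C)C(C)C | intermediate
14 | chloro(dimethyl)[(1E)-2-(propan-2-yl)buta-1,3-dien-1-yl]silane | C=C/C(C(C)C)=C/[Si](C)(C)Cl | intermediate
15 | {[(1S,2E)-2-ethylidenecyclopentyl]oxy}(dimethyl)[(1E)-2-(propan-2-yl)buta-1,3-dien-1-yl]silane | C=C/C(C(C)C)=C/[Si](C)(C)O[C@H]1CCC/C1=C\C | intermediate
16 | tricyclic allylsilane: 10-methyl-7-(propan-2-yl)spiro[4.5]dec-7-ene with an O–SiMe2 bridge from the C-1 oxygen to C-6 (O and C-6 on the same face of the cyclopentane; spiro and CH–CH3 centres as in 19; Si–CH centre either configuration) | C[Si]1(C)O[C@H]2CCC[C@@]23C1C(C(C)C)=CC[C@@H]3C | intermediate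
17 | dimethyl(trifluoroacetoxy)silyl ether of 18 | C[Si](C)(OC(=O)C(F)(F)F)O[C@H]1CCC[C@@]12C=C(C(C)C)CC[C@@H]2C | intermediate
18 | (1S,5R,10S)-10-methyl-7-(propan-2-yl)spiro[4.5]dec-6-en-1-ol | O[C@H]1CCC[C@@]12C=C(C(C)C)CC[C@@H]2C | intermediate
19 | (5R,10S)-10-methyl-7-(propan-2-yl)spiro[4.5]dec-6-en-1-one | O=C1CCC[C@@]12C=C(C(C)C)CC[C@@H]2C | intermediate
20 | (2RS,5R,10S)-2,10-dimethyl-7-(propan-2-yl)spiro[4.5]dec-6-en-1-one (both C-2 epimers) | O=C1C(C)CC[C@@]12C=C(C(C)C)CC[C@@H]2C | intermediate
21 | (5R,10S)-1-methoxy-2,10-dimethyl-7-(propan-2-yl)spiro[4.5]deca-1,6-diene | COC1=C(C)CC[C@@]12C=C(C(C)C)CC[C@@H]2C | intermediate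
22 | 2,4,6-trihydroxybenzaldehyde | O=Cc1c(O)cc(O)cc1O | starting material
23 | 2,4,6-tris[(tert-butoxycarbonyl)oxy]benzaldehyde | O=Cc1c(OC(=O)OC(C)(C)C)cc(OC(=O)OC(C)(C)C)cc1OC(=O)OC(C)(C)C | intermediate
24 | Grignard adduct after carbonate migration: 2-hydroxyaryl benzylic tert-butyl carbonate (as magnesium phenoxide, racemic) | CC(C)CC(OC(=O)OC(C)(C)C)c1c(O)cc(OC(=O)OC(C)(C)C)cc1OC(=O)OC(C)(C)C | intermediate
25 | (E)-o-quinone methide: 6-(3-methylbutylidene)-3,5-bis[(tert-butoxycarbonyl)oxy]cyclohexa-2,4-dien-1-one | CC(C)C/C=C1/C(=O)C=C(OC(=O)OC(C)(C)C)C=C1OC(=O)OC(C)(C)C | intermediate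
26 | cis-fused 2-methoxychroman ketal: target skeleton with OMe in place of H on the O–C carbon (OMe cis to the angular methyl), H at both formyl positions, OBoc at both phenols | CC(C)C[C@H]1c2c(OC(=O)OC(C)(C)C)cc(OC(=O)OC(C)(C)C)cc2O[C@@]2(OC)[C@]1(C)CC[C@@]21C=C(C(C)C)CC[C@@H]1C | intermediate
27 | chromane-5,7-diol: the target without its two formyl groups, all five stereocentres as in the target | CC(C)C[C@H]1c2c(O)cc(O)cc2O[C@H]2[C@]1(C)CC[C@@]21C=C(C(C)C)CC[C@@H]1C | intermediate
28 | 6,8-bis(dimethyliminiomethyl) dichloride of 27 | CC(C)C[C@H]1c2c(O)c(C=[N+](C)C)c(O)c(C=[N+](C)C)c2O[C@H]2[C@]1(C)CC[C@@]21C=C(C(C)C)CC[C@@H]1C.[Cl-].[Cl-] | intermediate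
29 | CNP0121396.2 | CC(C)C[C@H]1c2c(O)c(C=O)c(O)c(C=O)c2O[C@H]2[C@]1(C)CC[C@@]21C=C(C(C)C)CC[C@@H]1C | target

## Step count and risks

Total step count: 15. Longest linear sequence: 12 steps (steps 3–11 and 13–15, from 3-methylbutanal).

Three steps most likely to fail:

**Step 14.** The aluminium hydride may bind the ring oxygen and cleave the endocyclic aryl C–O bond (ring opening to a methyl ether), or the ion pair may separate before hydride transfer, so that hydride adds anti to the angular methyl and the trans-fused epimer results.

**Step 13.** The cycloaddition of the tetrasubstituted enol ether may be slower than self-condensation of the o-quinone methide, or control of the quinone methide geometry and of the enol ether face may be poor (epimers at the benzylic carbon or at the two ring-fusion carbons). The fallback leaves the route at 20 and 23 and returns at 26. The phenoxide carbonate 24 is generated from 23 and iBuMgBr at −78 °C, the potassium enolate of 20 (KN(SiMe3)2, THF) is added and the mixture is warmed. The released 25 is then captured by the far more nucleophilic enolate carbon (Michael addition), and the phenoxide closes onto the ketone to give the lactol F5. Acid-catalysed exchange (HC(OMe)3, MeOH, pyridinium 4-methylbenzenesulfonate) converts F5 into the methyl ketal 26.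

**Step 7.** The unactivated, trisubstituted dienophile may be too unreactive, so that diene oligomerisation or thermal loss of the labile dimethylsilyl ether competes at the temperature needed. The fallback leaves the route at 5 and 12 and returns at 19.
- 12 is lithiated as in step 6 and quenched with PhSSPh to give {[(1E)-2-(propan-2-yl)buta-1,3-dien-1-yl]sulfanyl}benzene F1.
- F1 and enone 5 are combined in an intermolecular Diels–Alder reaction catalysed by a chiral oxazaborolidinium salt: 3,3-diphenyl-1-(2-methylphenyl)hexahydropyrrolo[1,2-c][1,3,2]oxazaborole activated by HN(SO2CF3)2, the antipode being chosen by the usual enone-binding model for the (5R,10S) series. The sulfur-bearing diene terminus should bond to the α-carbon of the enone, because the 1-thio substituent overrides the 2-alkyl group, giving the 6-(phenylsulfanyl) spiro ketone F2.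
- Oxidation at sulfur (H2O2, (NH4)6Mo7O24 cat., EtOH) gives the allylic sulfone F3.
- Pd(PPh3)4/LiBHEt3 removes the sulfonyl group with hydride delivery to the allyl terminus remote from the spiro carbon, which places the double bond as in 18, and also reduces the ketone to the carbinol mixture F4.
- Dess–Martin oxidation of F4 returns 19.

Further compounds
F1 | step 7 | {[(1E)-2-(propan-2-yl)buta-1,3-dien-1-yl]sulfanyl}benzene | C=C/C(C(C)C)=C/Sc1ccccc1
F2 | step 7 | 10-methyl-6-(phenylsulfanyl)-7-(propan-2-yl)spiro[4.5]dec-7-en-1-one (spiro and CH–CH3 centres as in 19; C–S centre either configuration) | O=C1CCC[C@@]12C(Sc3ccccc3)C(C(C)C)=CC[C@@H]2C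
F3 | step 7 | 6-(benzenesulfonyl)-10-methyl-7-(propan-2-yl)spiro[4.5]dec-7-en-1-one (spiro and CH–CH3 centres as in 19) | O=C1CCC[C@@]12C(S(=O)(=O)c3ccccc3)C(C(C)C)=CC[C@@H]2C
F4 | step 7 | (1RS,5R,10S)-10-methyl-7-(propan-2-yl)spiro[4.5]dec-6-en-1-ol | OC1CCC[C@@]12C=C(C(C)C)CC[C@@H]2C
F5 | step 13 | lactol: 2-hydroxy analogue of ketal 26 (OH in place of OMe) | CC(C)C[C@H]1c2c(OC(=O)OC(C)(C)C)cc(OC(=O)OC(C)(C)C)cc2O[C@@]2(O)[C@]1(C)CC[C@@]21C=C(C(C)C)CC[C@@H]1C
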